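The numbers of this flask were drawn at random within sensible limits; the rest is arithmetic.

At early times a stirred flask of Z and G sends Z down two paths, to links Z.G and to rings Q, and the set-ups below differ in how much G stands beside Z while that happens.

    Z + G → Z.G (k1 = 42 L mol⁻¹ s⁻¹)
    Z + G → Q, rate k2*[Z] as long as [G] is above zero (k2 = 0.042 s⁻¹)
    Z + J → Z.J (k3 = 180 L mol⁻¹ s⁻¹)
    Z.G → L (k4 = 0.059 s⁻¹)
    Z + Z.G ⇌ Z.Z.G, settled at all times (K5 = 8500 L mol⁻¹)

| setting | summer | midnight | autumn | winter |
|---|---|---|---|---|
| Z | 2.0 mM | 2.0 mM | 2.0 mM | 2.0 mM |
| G | 2.10 mM | 2.10 mM (fed, over 7.50 s) | 2.10 mM | 2.10 mM |
| J | 0.200 mM | 0.200 mM | 0.200 mM | 0.200 mM |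
| remark | one stirred flow tank at steady state, fed with the mixture as stated, mean residence time 15 s | a stirred flask in which G is dosed at a steady rate over 7.50 s without added volume, worked up at 15 s | a closed flask charged with all of it at once and left for 15 s | a single well-mixed tank run continuously and read at steady state, 150 s in it on average |
| time |  | 15 s | 15 s |  |

- percent here means Z units held: one Z.Z.G counts as two
- what is said of Z.G includes Z.Z.G
- the stated concentrations are those of everything mixed, before any reaction; amounts are the same in each set-up
- the feed brings no volume worth counting
- in an amount of Z.G, one Z.Z.G counts as one Z.G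
- run time (midnight): 15 s

* the set-up with the highest share of Z.G in all that became Z.G or Q or L, at the outlet or at the end ("none" if the first two lie within 2 percentage points) (summer / midnight / autumn / winter / none)
* share of Z.G in all that became Z.G or Q or L, at the outlet or at the end, summer
* share of Z.G in all that became Z.G or Q or L, at the outlet or at the end, midnight
* share of Z.G in all that became Z.G or Q or L, at the outlet or at the end, autumn
* share of Z.G in all that became Z.G or Q or L, at the outlet or at the end, winter

Let g be the fraction of the charged G still present. Per Z present, the step to Z.G slows as g falls, while the step to Q keeps its pace as long as G lasts. Of what these two paths take, Z.G therefore receives g/(g+gc), a selectivity set by the crossover fraction gc = k2/(k1 cB), the fraction of G left at which both paths run equally fast, 0.476.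

In autumn g starts at one, which gives 67.7 %. We guess that G falls to half its charge by 15 s, where the rule gives 51.2 %, so we reckon about 59.5 % for autumn, before any loss to L. At midnight g starts from zero, and while g is under gc, Q forms faster than Z.G. The winter tank holds its contents 150 s on average, far longer than the 12 s half-life of free Z.G on its way to L, so we expect Z.G to be lost to L there. Our reckoning goes no further: it gives a figure for autumn and none for summer, so it ranks no set-up first.

The forecast names autumn, with 63.2 % for summer, 54 % for midnight, 65.5 % for autumn and 11 % for winter. Its autumn figure lies above ours. For midnight it argues that “dosing G keeps it scarce while Z is plentiful”.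

The simulation gives autumn as best, with 48.2 % for summer, 40.2 % for midnight, 52.9 % for autumn and 7.21 % for winter.

With everything as charged in autumn, Z has a half-life of 7.9 s by the step to Z.G and 16.5 s by the step to Q, so the first path starts twice as fast, which is the starting 67.7 %. Put into the rule as though each share were the split of the two paths, with nothing gone to L and no second Z held in Z.Z.G, the autumn reading of 52.9 % corresponds to g = 0.534, and the midnight reading of 40.2 % to g = 0.320.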